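(The earlier runs and the new flask come from a simulation from invented constants; the scatter is artificial.)

In this closed, stirred vessel we must decide whether the charge stands as written.

| flask | starting material | reagent | second substrate | third substrate | remark | time |
|---|---|---|---|---|---|---|
| blue | 0.34 mM | 0.65 mM | 0.50 mM | 0.10 mM | run made earlier |  |
| green | 0.75 mM | 0.65 mM | 0.50 mM | 0.10 mM | run made earlier |  |
| flask | 0.50 mM | 0.650 mM | 0.500 mM | 0.100 mM |  | 3.0 min |

| run | time / s | target / % | starting material / % |
|---|---|---|---|
| blue | 12.0 | 80.8 | 18.7 |
| blue | 20.0 | 88.9 | 10.8 |
| blue | 40.0 | 91.1 | 1.5 |
| blue | 60.0 | 92.4 | 1.7 |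
| blue | 120 | 88.0 | 0.4 |
| green | 12.0 | 62.9 | 39.1 |
| green | 20.0 | 64.9 | 34.3 |
| green | 40.0 | 65.6 | 33.8 |
| green | 60.0 | 63.2 | 31.8 |
| green | 120 | 57.8 | 35.8 |

(scatter of a reading: 1 percentage point)

* the best time, 3.0 min at the latest, for target
* the amount of target, in percent of the starting material charged, at that time

- steps that have been proposed: starting material + reagent -> target; second substrate + reagent -> second product; third substrate + reagent -> third product; target -> over-reaction product

We carry one number, the reagent cover 1.10: the reagent left once the third substrate has taken its whole charge, per starting material charged.

cover = (reagent − third substrate) / starting material = (0.650 mM − 0.100 mM) / 0.50 mM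

The blue run had a cover of 1.62 and its starting material read 0.4% at 120 s. The green run had 0.733, and its reading at 40.0 s shows 66.2% converted; we take the reagent as the limiting reagent there. If the third substrate took its whole charge and the reagent was used up at that reading, the second substrate in the green run took about

0.0535 mM

After the third substrate's charge and the starting material's charge, the flask has a reagent margin of

0.0500 mM

which is about the same as that take. We therefore leave the charge as written and expect some starting material to stay. If the second substrate takes what we reckoned for the green run, we reckon conversion in the flask at 99.3%, and lower if it takes more.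

The forecast reads the green run as “the reagent has run out” and gives 85% at 0.5 min, with ranges 81% to 89% and 0.3 min to 0.9 min.

The flask gives 84.8% at 0.763 min, and at one and a half the best time it still holds 83.9%.

    starting material + reagent → target (k = 480 L mol⁻¹ s⁻¹)
    second substrate + reagent → second product (k = 41.0 L mol⁻¹ s⁻¹)
    third substrate + reagent → third product (k = 5600 L mol⁻¹ s⁻¹)
    target → over-reaction product (k = 0.00120 s⁻¹)

With its cover of 1.10, the flask had a margin of 0.0500 mM; by 3.00 min the second product stood at 0.0938 mM and starting material at 8.78%. The neighbouring flask with 1.2 mM of starting material has a cover of 0.458, which is less than one. Its target peaked at 43.0%, just under that cover, and at 3.00 min that neighbouring flask held 35.4% target with 56.2% starting material.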